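**Retrosynthetic overview**
1. Target 37 comes from lactone 31 by unmasking O9 (TBS) and then O8 (PMB) one at a time and acylating each (angelate, then acetate).
2. Lactone 31 comes from hydroxy ester 30, made by intramolecular Cr(II) 2‑(methoxycarbonyl)allylation of bromo enal 28 (C6–C7 bond); the ten‑membered carbocycle closes first, the γ‑lactone second.
3. Bromo enal 28 comes from the Morita–Baylis–Hillman adduct of C7 aldehyde 23 with methyl acrylate (C11–C13).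
4. The C9–C10 bond comes from chelation‑controlled addition of the (Z)‑alkenylmagnesium derived from iodide 17 (geraniol, Stork–Zhao olefination) to glyceraldehyde derivative 8.
5. C8, the first stereocentre, comes from lipase desymmetrisation of prochiral diacetate 4, made from achiral 1,3‑O‑benzylideneglycerol.

Assumption: the lipase distinguishes the enantiotopic acetates of the 2‑O‑(4‑methoxybenzyl) substrate in the same sense as I recall for the 2‑O‑benzyl analogue (hydrolysis leaves the (R)‑monoacetate). C1–C15 in the text are germacrane numbers of the target.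

**Step 1**
Reactants: 1 2‑phenyl‑1,3‑dioxan‑5‑ol (1,3‑O‑benzylideneglycerol)
Product: 2 5‑[(4‑methoxybenzyl)oxy]‑2‑phenyl‑1,3‑dioxane
Conditions: NaH, PMBCl, TBAI (cat.), DMF, 0 °C → rt
Reagents that add atoms: 4‑methoxybenzyl chloride (COc1ccc(CCl)cc1)
Why: Williamson ether synthesis on the only free hydroxyl places the chelating, DDQ‑labile PMB group on the future O8; no stereocentre is formed.

**Step 2**
Reactants: 2 5‑[(4‑methoxybenzyl)oxy]‑2‑phenyl‑1,3‑dioxane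
Product: 3 2‑[(4‑methoxybenzyl)oxy]propane‑1,3‑diol
Conditions: AcOH/H2O (4:1), 45 °C
Reagents that add atoms: none
Why: Mild acid hydrolysis cleaves the benzylidene acetal while the PMB ether survives, giving the prochiral diol.

**Step 3**
Reactants: 3 2‑[(4‑methoxybenzyl)oxy]propane‑1,3‑diol
Product: 4 2‑[(4‑methoxybenzyl)oxy]propane‑1,3‑diyl diacetate
Conditions: Ac2O, pyridine, DMAP (cat.), CH2Cl2, rt
Reagents that add atoms: acetic anhydride (CC(=O)OC(C)=O)
Why: Exhaustive acetylation gives the prochiral diester that the enzyme needs.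

**Step 4**
Reactants: 4 2‑[(4‑methoxybenzyl)oxy]propane‑1,3‑diyl diacetate
Product: 5 (R)‑3‑hydroxy‑2‑[(4‑methoxybenzyl)oxy]propyl acetate
Conditions: lipase (Burkholderia cepacia lipase), 0.1 M phosphate buffer pH 7.0, 25 °C, stopped after one acetate is hydrolysed
Reagents that add atoms: none
Why: Enzymatic desymmetrisation: the lipase hydrolyses only the pro‑S acetoxymethyl arm of the prochiral diester, which sets the C8 stereocentre (R) by asymmetric catalysis.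

**Step 5**
Reactants: 5 (R)‑3‑hydroxy‑2‑[(4‑methoxybenzyl)oxy]propyl acetate
Product: 6 (S)‑2‑[(4‑methoxybenzyl)oxy]‑3‑[(triethylsilyl)oxy]propyl acetate
Conditions: TESCl, imidazole, CH2Cl2, 0 °C
Reagents that add atoms: chlorotriethylsilane (CC[Si](CC)(CC)Cl)
Why: Prompt silylation of the free arm (future C7–O) fixes the differentiation of the two arms before any acetyl migration; the descriptor changes only through CIP priorities.

**Step 6**
Reactants: 6 (S)‑2‑[(4‑methoxybenzyl)oxy]‑3‑[(triethylsilyl)oxy]propyl acetate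
Product: 7 (S)‑2‑[(4‑methoxybenzyl)oxy]‑3‑[(triethylsilyl)oxy]propan‑1‑ol
Conditions: DIBAL‑H (2.2 equiv), CH2Cl2, −78 °C; Rochelle salt
Reagents that add atoms: none
Why: Reductive removal of the acetate at −78 °C avoids the basic conditions that could cause 1,3‑silyl migration and so erode the ee.

**Step 7**
Reactants: 7 (S)‑2‑[(4‑methoxybenzyl)oxy]‑3‑[(triethylsilyl)oxy]propan‑1‑ol
Product: 8 (R)‑2‑[(4‑methoxybenzyl)oxy]‑3‑[(triethylsilyl)oxy]propanal
Conditions: Dess–Martin periodinane, pyridine, CH2Cl2, 0 °C → rt; used crude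
Reagents that add atoms: none
Why: Dess–Martin oxidation under buffered, non‑basic conditions gives the α‑alkoxy aldehyde (C9) without epimerising C8.

**Step 8**
Reactants: 9 geraniol
Product: 10 tert‑butyl{[(2E)‑3,7‑dimethylocta‑2,6‑dien‑1‑yl]oxy}dimethylsilane
Conditions: TBSCl, imidazole, DMF, 0 °C → rt
Reagents that add atoms: tert‑butyldimethylsilyl chloride (CC(C)(C)[Si](C)(C)Cl)
Why: Standard silylation protects the future C6 oxygen; the 2E alkene of geraniol becomes the 4E alkene of the target.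

**Step 9**
Reactants: 10 tert‑butyl{[(2E)‑3,7‑dimethylocta‑2,6‑dien‑1‑yl]oxy}dimethylsilane
Product: 11 racemic tert‑butyl{[(2E)‑5‑(3,3‑dimethyloxiran‑2‑yl)‑3‑methylpent‑2‑en‑1‑yl]oxy}dimethylsilane
Conditions: mCPBA (1.05 equiv), CH2Cl2, −20 °C
Reagents that add atoms: mCPBA (O=C(OO)c1cccc(Cl)c1)
Why: Prilezhaev epoxidation goes to the more electron‑rich remote alkene rather than the one deactivated by the allylic silyloxy group; the epoxide is racemic and its stereocentre is destroyed in step 10.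

**Step 10**
Reactants: 11 racemic 6,7‑epoxygeranyl TBS ether
Product: 12 (E)‑6‑[(tert‑butyldimethylsilyl)oxy]‑4‑methylhex‑4‑enal
Conditions: H5IO6 (1.2 equiv), Et2O/THF, 0 °C, 30 min
Reagents that add atoms: none
Why: Periodic acid opens the epoxide and cleaves the resulting glycol (Malaprade cleavage), excising acetone and leaving the C1 aldehyde with the trisubstituted E alkene intact.

**Step 11**
Reactants: 12 (E)‑6‑[(tert‑butyldimethylsilyl)oxy]‑4‑methylhex‑4‑enal, 13 ethyltriphenylphosphonium iodide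
Product: 17 tert‑butyl{[(2E,6Z)‑7‑iodo‑3‑methylocta‑2,6‑dien‑1‑yl]oxy}dimethylsilane, via ethylidenetriphenylphosphorane 14 (not isolated), via (1‑iodoethyl)triphenylphosphonium iodide 15 (not isolated), via (1‑iodoethylidene)triphenylphosphorane 16 (not isolated)
Conditions: 13, n‑BuLi, THF, 0 °C; I2, −78 °C; NaHMDS, −78 → −20 °C; then 12, −78 °C → rt
Reagents that add atoms: iodine (II)
Why: Stork–Zhao olefination: the non‑stabilised α‑iodo ylide reacts under kinetic control through the cis‑oxaphosphetane to give the (Z)‑2‑iodoalkene (typically ≥10:1), which fixes the 1(10)Z geometry and supplies C10 and C14.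

**Step 12**
Reactants: 17 tert‑butyl{[(2E,6Z)‑7‑iodo‑3‑methylocta‑2,6‑dien‑1‑yl]oxy}dimethylsilane, 8 (R)‑2‑[(4‑methoxybenzyl)oxy]‑3‑[(triethylsilyl)oxy]propanal
Product: 20 (2R,3R,4Z,8E)‑10‑[(tert‑butyldimethylsilyl)oxy]‑2‑[(4‑methoxybenzyl)oxy]‑4,8‑dimethyl‑1‑[(triethylsilyl)oxy]deca‑4,8‑dien‑3‑ol, via alkenyllithium 18 (not isolated), via alkenylmagnesium bromide 19 (not isolated)
Conditions: 17, t‑BuLi (2.1 equiv), Et2O, −78 °C; MgBr2·OEt2, −78 → −40 °C; then 8 precomplexed with MgBr2·OEt2, CH2Cl2, −78 °C; aq. NH4Cl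
Reagents that add atoms: none
Why: Lithium–iodine exchange with retention of alkene geometry, transmetalation to magnesium and Cram‑chelate addition (Mg bridges the aldehyde and α‑OPMB oxygens, the silyl ether does not chelate) give the 8,9‑syn alcohol, i.e. 9R; the minor 9‑epimer is removed by chromatography.

**Step 13**
Reactants: 20 the C9 alcohol
Product: 21 (2R,3R,4Z,8E)‑3,10‑bis[(tert‑butyldimethylsilyl)oxy]‑2‑[(4‑methoxybenzyl)oxy]‑4,8‑dimethyl‑1‑[(triethylsilyl)oxy]deca‑4,8‑diene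
Conditions: TBSOTf, 2,6‑lutidine, CH2Cl2, −78 → 0 °C
Reagents that add atoms: tert‑butyldimethylsilyl triflate (CC(C)(C)[Si](C)(C)OS(=O)(=O)C(F)(F)F)
Why: The silyl triflate silylates the hindered allylic C9 hydroxyl, giving three silyl ethers of graded lability (primary TES < primary TBS < hindered secondary TBS).

**Step 14**
Reactants: 21 the tris‑silyl ether
Product: 22 (2R,3R,4Z,8E)‑3,10‑bis[(tert‑butyldimethylsilyl)oxy]‑2‑[(4‑methoxybenzyl)oxy]‑4,8‑dimethyldeca‑4,8‑dien‑1‑ol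
Conditions: PPTS (0.2 equiv), MeOH/CH2Cl2 (1:1), 0 °C
Reagents that add atoms: none
Why: Acid‑catalysed methanolysis removes the primary TES ether about two orders of magnitude faster than either TBS ether, freeing only the C7 hydroxyl.

**Step 15**
Reactants: 22 the C7 alcohol
Product: 23 (2S,3R,4Z,8E)‑3,10‑bis[(tert‑butyldimethylsilyl)oxy]‑2‑[(4‑methoxybenzyl)oxy]‑4,8‑dimethyldeca‑4,8‑dienal
Conditions: Dess–Martin periodinane, pyridine, CH2Cl2, 0 °C → rt; used at once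
Reagents that add atoms: none
Why: Dess–Martin oxidation gives the C7 aldehyde without epimerising the α‑alkoxy centre C8 (the 2S descriptor is a CIP priority change only).

**Step 16**
Reactants: 23 the C7 aldehyde, 24 methyl acrylate
Product: 25 methyl (4R,5R,6Z,10E)‑5,12‑bis[(tert‑butyldimethylsilyl)oxy]‑3‑hydroxy‑4‑[(4‑methoxybenzyl)oxy]‑6,10‑dimethyl‑2‑methylidenedodeca‑6,10‑dienoate (C3 epimer mixture)
Conditions: methyl acrylate (10 equiv), DABCO (1.0 equiv), MeOH (2 equiv), rt, 3–5 d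
Reagents that add atoms: none
Why: Morita–Baylis–Hillman reaction of the activated α‑alkoxy aldehyde installs C11–C13; the new carbinol centre (C7) is left uncontrolled because it becomes sp2 in step 19.

**Step 17**
Reactants: 25 the Morita–Baylis–Hillman adduct
Product: 26 methyl (4R,5R,6Z,10E)‑5‑[(tert‑butyldimethylsilyl)oxy]‑3,12‑dihydroxy‑4‑[(4‑methoxybenzyl)oxy]‑6,10‑dimethyl‑2‑methylidenedodeca‑6,10‑dienoate
Conditions: HF·pyridine, pyridine, THF, 0 °C
Reagents that add atoms: none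
Why: Buffered HF cleaves the unhindered primary allylic TBS ether (C6–O) well before the hindered secondary TBS ether at C9.

**Step 18**
Reactants: 26 the diol
Product: 27 methyl (4R,5R,6Z,10E)‑5‑[(tert‑butyldimethylsilyl)oxy]‑3‑hydroxy‑4‑[(4‑methoxybenzyl)oxy]‑6,10‑dimethyl‑2‑methylidene‑12‑oxododeca‑6,10‑dienoate
Conditions: MnO2 (20 equiv), CH2Cl2, rt
Reagents that add atoms: none
Why: MnO2 oxidises the electron‑rich primary allylic alcohol to the E enal, while the hindered secondary alcohol next to the electron‑poor acrylate is inert.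

**Step 19**
Reactants: 27 the hydroxy enal
Product: 28 methyl (2Z,4R,5R,6Z,10E)‑2‑(bromomethyl)‑5‑[(tert‑butyldimethylsilyl)oxy]‑4‑[(4‑methoxybenzyl)oxy]‑6,10‑dimethyl‑12‑oxododeca‑2,6,10‑trienoate
Conditions: NBS, Me2S, CH2Cl2, −20 °C (reagent preformed); then 27, → 0 °C
Reagents that add atoms: N‑bromosuccinimide (O=C1CCC(=O)N1Br)
Why: The Corey–Kim‑type bromosulfonium reagent activates the hydroxyl and bromide attacks SN2′, giving the rearranged (Z)‑2‑(bromomethyl)enoate; the enal and the other alkenes are untouched.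

**Step 20**
Reactants: 28 the bromo enal
Product: 30 methyl 6α‑hydroxy‑8α‑[(4‑methoxybenzyl)oxy]‑9β‑[(tert‑butyldimethylsilyl)oxy]germacra‑1(10)Z,4E,11(13)‑trien‑12‑oate, via allylchromium dichloride 29 (not isolated)
Conditions: CrCl2 (10 equiv), DMF/THF, rt, slow addition of 28 (final 2 mM); aqueous work‑up
Reagents that add atoms: none
Why: Intramolecular Nozaki–Hiyama (Barbier‑type) 2‑(methoxycarbonyl)allylation closes the ten‑membered ring at C6–C7: with C8–H eclipsing the C7=C11 bond (minimal A(1,3) strain) the tethered aldehyde reaches C7 anti to OPMB (7S), and the ring‑enforced anti addition that I recall for costunolide‑type closures gives 6R.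

**Step 21**
Reactants: 30 the hydroxy ester
Product: 31 8α‑[(4‑methoxybenzyl)oxy]‑9β‑[(tert‑butyldimethylsilyl)oxy]germacra‑1(10)Z,4E,11(13)‑trien‑12,6α‑olide
Conditions: PPTS (0.1 equiv), toluene, 50 °C
Reagents that add atoms: none
Why: Mild acid‑catalysed transesterification closes the trans‑fused α‑methylene‑γ‑butyrolactone with retention at C6 and C7 (this may already occur in part during step 20).

**Step 22**
Reactants: 31 the protected lactone
Product: 32 9β‑hydroxy‑8α‑[(4‑methoxybenzyl)oxy]germacra‑1(10)Z,4E,11(13)‑trien‑12,6α‑olide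
Conditions: HF·pyridine, pyridine, THF, 0 °C → rt
Reagents that add atoms: none
Why: Buffered fluoride removes the last silyl ether without base (no translactonisation, no addition to the methylene lactone) and without acid strong enough for transannular cyclisation.

**Step 23**
Reactants: 32 the C9 alcohol, 33 angelic acid
Product: 35 9β‑angeloyloxy‑8α‑[(4‑methoxybenzyl)oxy]germacra‑1(10)Z,4E,11(13)‑trien‑12,6α‑olide, via angelic 2,4,6‑trichlorobenzoic anhydride 34 (not isolated)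
Conditions: 33, 2,4,6‑trichlorobenzoyl chloride, Et3N, toluene, rt; then 32, 75 °C
Reagents that add atoms: none
Why: Yamaguchi‑type mixed‑anhydride acylation without DMAP transfers the angeloyl group to the hindered allylic alcohol with retention at C9 and without Z → E isomerisation to the tiglate.

**Step 24**
Reactants: 35 the 9‑angelate
Product: 36 9β‑angeloyloxy‑8α‑hydroxygermacra‑1(10)Z,4E,11(13)‑trien‑12,6α‑olide
Conditions: DDQ, CH2Cl2/pH 7 phosphate buffer (10:1), 0 °C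
Reagents that add atoms: none
Why: Oxidative PMB cleavage under neutral conditions frees O8 without touching the esters, the diene or the methylene lactone.

**Step 25**
Reactants: 36 the C8 alcohol
Product: 37 8α‑acetoxy‑9β‑angeloyloxygermacra‑1(10)Z,4E,11(13)‑trien‑12,6α‑olide (6R,7S,8R,9R; CNP0200690.1)
Conditions: Ac2O, pyridine, DMAP (cat.), CH2Cl2, 0 °C → rt
Reagents that add atoms: acetic anhydride (CC(=O)OC(C)=O)
Why: Fast acetylation of the secondary alcohol with retention at C8 completes the target before acyl migration or relactonisation can compete.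

**Compound list**
1 | 2‑phenyl‑1,3‑dioxan‑5‑ol (1,3‑O‑benzylideneglycerol, achiral) | OC1COC(c2ccccc2)OC1 | starting material
2 | 5‑[(4‑methoxybenzyl)oxy]‑2‑phenyl‑1,3‑dioxane | COc1ccc(COC2COC(c3ccccc3)OC2)cc1 | intermediate
3 | 2‑[(4‑methoxybenzyl)oxy]propane‑1,3‑diol | COc1ccc(COC(CO)CO)cc1 | intermediate
4 | 2‑[(4‑methoxybenzyl)oxy]propane‑1,3‑diyl diacetate | COc1ccc(COC(COC(C)=O)COC(C)=O)cc1 | intermediate
5 | (R)‑3‑hydroxy‑2‑[(4‑methoxybenzyl)oxy]propyl acetate | CC(=O)OC[C@H](OCc1ccc(OC)cc1)CO | intermediate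
6 | (S)‑2‑[(4‑methoxybenzyl)oxy]‑3‑[(triethylsilyl)oxy]propyl acetate | CC(=O)OC[C@H](OCc1ccc(OC)cc1)CO[Si](CC)(CC)CC | intermediate
7 | (S)‑2‑[(4‑methoxybenzyl)oxy]‑3‑[(triethylsilyl)oxy]propan‑1‑ol | OC[C@H](OCc1ccc(OC)cc1)CO[Si](CC)(CC)CC | intermediate
8 | (R)‑2‑[(4‑methoxybenzyl)oxy]‑3‑[(triethylsilyl)oxy]propanal | O=C[C@H](OCc1ccc(OC)cc1)CO[Si](CC)(CC)CC | intermediate
9 | geraniol | CC(C)=CCC/C(C)=C/CO | starting material
10 | tert‑butyl{[(2E)‑3,7‑dimethylocta‑2,6‑dien‑1‑yl]oxy}dimethylsilane | CC(C)=CCC/C(C)=C/CO[Si](C)(C)C(C)(C)C | intermediate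
11 | racemic tert‑butyl{[(2E)‑5‑(3,3‑dimethyloxiran‑2‑yl)‑3‑methylpent‑2‑en‑1‑yl]oxy}dimethylsilane | CC1(C)OC1CC/C(C)=C/CO[Si](C)(C)C(C)(C)C | intermediate
12 | (E)‑6‑[(tert‑butyldimethylsilyl)oxy]‑4‑methylhex‑4‑enal | O=CCC/C(C)=C/CO[Si](C)(C)C(C)(C)C | intermediate
13 | ethyltriphenylphosphonium iodide | CC[P+](c1ccccc1)(c1ccccc1)c1ccccc1.[I-] | starting material
14 | ethylidenetriphenylphosphorane | CC=P(c1ccccc1)(c1ccccc1)c1ccccc1 | intermediate
15 | (1‑iodoethyl)triphenylphosphonium iodide | CC(I)[P+](c1ccccc1)(c1ccccc1)c1ccccc1.[I-] | intermediate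
16 | (1‑iodoethylidene)triphenylphosphorane | CC(I)=P(c1ccccc1)(c1ccccc1)c1ccccc1 | intermediate
17 | tert‑butyl{[(2E,6Z)‑7‑iodo‑3‑methylocta‑2,6‑dien‑1‑yl]oxy}dimethylsilane | C/C(I)=C/CC/C(C)=C/CO[Si](C)(C)C(C)(C)C | intermediate
18 | (2E,6E)‑8‑[(tert‑butyldimethylsilyl)oxy]‑6‑methylocta‑2,6‑dien‑2‑yllithium | [Li]/C(C)=C\CC/C(C)=C/CO[Si](C)(C)C(C)(C)C | intermediate
19 | (2Z,6E)‑8‑[(tert‑butyldimethylsilyl)oxy]‑6‑methylocta‑2,6‑dien‑2‑ylmagnesium bromide | Br[Mg]/C(C)=C\CC/C(C)=C/CO[Si](C)(C)C(C)(C)C | intermediate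
20 | (2R,3R,4Z,8E)‑10‑[(tert‑butyldimethylsilyl)oxy]‑2‑[(4‑methoxybenzyl)oxy]‑4,8‑dimethyl‑1‑[(triethylsilyl)oxy]deca‑4,8‑dien‑3‑ol | CC[Si](CC)(CC)OC[C@@H](OCc1ccc(OC)cc1)[C@H](O)/C(C)=C\CC/C(C)=C/CO[Si](C)(C)C(C)(C)C | intermediate
21 | (2R,3R,4Z,8E)‑3,10‑bis[(tert‑butyldimethylsilyl)oxy]‑2‑[(4‑methoxybenzyl)oxy]‑4,8‑dimethyl‑1‑[(triethylsilyl)oxy]deca‑4,8‑diene | CC[Si](CC)(CC)OC[C@@H](OCc1ccc(OC)cc1)[C@H](O[Si](C)(C)C(C)(C)C)/C(C)=C\CC/C(C)=C/CO[Si](C)(C)C(C)(C)C | intermediate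
22 | (2R,3R,4Z,8E)‑3,10‑bis[(tert‑butyldimethylsilyl)oxy]‑2‑[(4‑methoxybenzyl)oxy]‑4,8‑dimethyldeca‑4,8‑dien‑1‑ol | OC[C@@H](OCc1ccc(OC)cc1)[C@H](O[Si](C)(C)C(C)(C)C)/C(C)=C\CC/C(C)=C/CO[Si](C)(C)C(C)(C)C | intermediate
23 | (2S,3R,4Z,8E)‑3,10‑bis[(tert‑butyldimethylsilyl)oxy]‑2‑[(4‑methoxybenzyl)oxy]‑4,8‑dimethyldeca‑4,8‑dienal | O=C[C@@H](OCc1ccc(OC)cc1)[C@H](O[Si](C)(C)C(C)(C)C)/C(C)=C\CC/C(C)=C/CO[Si](C)(C)C(C)(C)C | intermediate
24 | methyl acrylate | C=CC(=O)OC | starting material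
25 | methyl (4R,5R,6Z,10E)‑5,12‑bis[(tert‑butyldimethylsilyl)oxy]‑3‑hydroxy‑4‑[(4‑methoxybenzyl)oxy]‑6,10‑dimethyl‑2‑methylidenedodeca‑6,10‑dienoate (C3 epimers) | COC(=O)C(=C)C(O)[C@@H](OCc1ccc(OC)cc1)[C@H](O[Si](C)(C)C(C)(C)C)/C(C)=C\CC/C(C)=C/CO[Si](C)(C)C(C)(C)C | intermediate
26 | methyl (4R,5R,6Z,10E)‑5‑[(tert‑butyldimethylsilyl)oxy]‑3,12‑dihydroxy‑4‑[(4‑methoxybenzyl)oxy]‑6,10‑dimethyl‑2‑methylidenedodeca‑6,10‑dienoate (C3 epimers) | COC(=O)C(=C)C(O)[C@@H](OCc1ccc(OC)cc1)[C@H](O[Si](C)(C)C(C)(C)C)/C(C)=C\CC/C(C)=C/CO | intermediate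
27 | methyl (4R,5R,6Z,10E)‑5‑[(tert‑butyldimethylsilyl)oxy]‑3‑hydroxy‑4‑[(4‑methoxybenzyl)oxy]‑6,10‑dimethyl‑2‑methylidene‑12‑oxododeca‑6,10‑dienoate (C3 epimers) | COC(=O)C(=C)C(O)[C@@H](OCc1ccc(OC)cc1)[C@H](O[Si](C)(C)C(C)(C)C)/C(C)=C\CC/C(C)=C/C=O | intermediate
28 | methyl (2Z,4R,5R,6Z,10E)‑2‑(bromomethyl)‑5‑[(tert‑butyldimethylsilyl)oxy]‑4‑[(4‑methoxybenzyl)oxy]‑6,10‑dimethyl‑12‑oxododeca‑2,6,10‑trienoate | COC(=O)/C(CBr)=C/[C@@H](OCc1ccc(OC)cc1)[C@H](O[Si](C)(C)C(C)(C)C)/C(C)=C\CC/C(C)=C/C=O | intermediate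
29 | allylchromium(III) dichloride from 28 (CrCl2 in place of Br) | COC(=O)/C(C[Cr](Cl)Cl)=C/[C@@H](OCc1ccc(OC)cc1)[C@H](O[Si](C)(C)C(C)(C)C)/C(C)=C\CC/C(C)=C/C=O | intermediate
30 | methyl 6α‑hydroxy‑8α‑[(4‑methoxybenzyl)oxy]‑9β‑[(tert‑butyldimethylsilyl)oxy]germacra‑1(10)Z,4E,11(13)‑trien‑12‑oate | C=C(C(=O)OC)[C@H]1[C@H](O)/C=C(\C)CC/C=C(/C)[C@@H](O[Si](C)(C)C(C)(C)C)[C@@H]1OCc1ccc(OC)cc1 | intermediate
31 | 8α‑[(4‑methoxybenzyl)oxy]‑9β‑[(tert‑butyldimethylsilyl)oxy]germacra‑1(10)Z,4E,11(13)‑trien‑12,6α‑olide | C=C1C(=O)O[C@@H]2/C=C(\C)CC/C=C(/C)[C@@H](O[Si](C)(C)C(C)(C)C)[C@H](OCc3ccc(OC)cc3)[C@@H]12 | intermediate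
32 | 9β‑hydroxy‑8α‑[(4‑methoxybenzyl)oxy]germacra‑1(10)Z,4E,11(13)‑trien‑12,6α‑olide | C=C1C(=O)O[C@@H]2/C=C(\C)CC/C=C(/C)[C@@H](O)[C@H](OCc3ccc(OC)cc3)[C@@H]12 | intermediate
33 | angelic acid ((Z)‑2‑methylbut‑2‑enoic acid) | C/C=C(/C)C(=O)O | starting material
34 | angelic 2,4,6‑trichlorobenzoic anhydride | C/C=C(/C)C(=O)OC(=O)c1c(Cl)cc(Cl)cc1Cl | intermediate
35 | 9β‑angeloyloxy‑8α‑[(4‑methoxybenzyl)oxy]germacra‑1(10)Z,4E,11(13)‑trien‑12,6α‑olide | C=C1C(=O)O[C@@H]2/C=C(\C)CC/C=C(/C)[C@@H](OC(=O)/C(C)=C\C)[C@H](OCc3ccc(OC)cc3)[C@@H]12 | intermediate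
36 | 9β‑angeloyloxy‑8α‑hydroxygermacra‑1(10)Z,4E,11(13)‑trien‑12,6α‑olide | C=C1C(=O)O[C@@H]2/C=C(\C)CC/C=C(/C)[C@@H](OC(=O)/C(C)=C\C)[C@H](O)[C@@H]12 | intermediate
37 | 8α‑acetoxy‑9β‑angeloyloxygermacra‑1(10)Z,4E,11(13)‑trien‑12,6α‑olide (6R,7S,8R,9R) | C=C1C(=O)O[C@@H]2/C=C(\C)CC/C=C(/C)[C@@H](OC(=O)/C(C)=C\C)[C@H](OC(C)=O)[C@@H]12 | target

**Totals and risks**
Total step count: 25. Longest linear sequence: 21 steps (steps 1–7, then 12–25).

Most likely to fail: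

- **Step 20 (ten‑membered ring closure; yield and facial selectivity).** The fallback sets out from 23 and returns at 30. Horner–Wadsworth–Emmons reaction of 23 with methyl 2‑(diethoxyphosphoryl)‑3‑(trimethylsilyl)propanoate (NaH, DME, 0 °C) gives the 2‑(trimethylsilylmethyl)enoate F2. HF·pyridine/pyridine frees the primary allylic alcohol F3, and MnO2 gives the enal allylsilane F4. BF3·OEt2 in CH2Cl2 at −78 °C under high dilution then closes the ring by an intramolecular Hosomi–Sakurai allylation through an open transition state, a different stereochemical manifold from the chromium chelate, to give 30.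

- **Step 16 (Morita–Baylis–Hillman reaction on a hindered, epimerisable aldehyde; slow, possible loss of C8 integrity).** The fallback sets out from 23 and returns at 25. Hydroalumination of methyl propiolate with DIBAL‑H/NMO in THF at 0 °C gives the vinylalane [1‑(methoxycarbonyl)vinyl]diisobutylalane F1. It adds to 23 within hours at 0 °C → rt (vinylalumination) to give 25 without any amine base.

- **Step 23 (angeloylation of a hindered allylic alcohol; slow acylation or leakage to the tiglate).** The fallback sets out from 32 and returns at 35. DCC/DMAP esterification of 32 with 2‑[bis(2,2,2‑trifluoroethoxy)phosphoryl]propanoic acid gives the phosphonate ester F5. Still–Gennari olefination of F5 with acetaldehyde (KHMDS, 18‑crown‑6, THF, −78 °C) builds the (Z)‑2‑methylbut‑2‑enoate on the molecule and gives 35.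

**Further compounds**
F1 | step 16 | [1‑(methoxycarbonyl)vinyl]diisobutylalane | COC(=O)C(=C)[Al](CC(C)C)CC(C)C
F2 | step 20 | methyl (4R,5R,6Z,10E)‑5,12‑bis[(tert‑butyldimethylsilyl)oxy]‑4‑[(4‑methoxybenzyl)oxy]‑6,10‑dimethyl‑2‑[(trimethylsilyl)methyl]dodeca‑2,6,10‑trienoate (2E/2Z mixture) | COC(=O)C(C[Si](C)(C)C)=C[C@@H](OCc1ccc(OC)cc1)[C@H](O[Si](C)(C)C(C)(C)C)/C(C)=C\CC/C(C)=C/CO[Si](C)(C)C(C)(C)C
F3 | step 20 | methyl (4R,5R,6Z,10E)‑5‑[(tert‑butyldimethylsilyl)oxy]‑12‑hydroxy‑4‑[(4‑methoxybenzyl)oxy]‑6,10‑dimethyl‑2‑[(trimethylsilyl)methyl]dodeca‑2,6,10‑trienoate | COC(=O)C(C[Si](C)(C)C)=C[C@@H](OCc1ccc(OC)cc1)[C@H](O[Si](C)(C)C(C)(C)C)/C(C)=C\CC/C(C)=C/CO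
F4 | step 20 | methyl (4R,5R,6Z,10E)‑5‑[(tert‑butyldimethylsilyl)oxy]‑4‑[(4‑methoxybenzyl)oxy]‑6,10‑dimethyl‑12‑oxo‑2‑[(trimethylsilyl)methyl]dodeca‑2,6,10‑trienoate | COC(=O)C(C[Si](C)(C)C)=C[C@@H](OCc1ccc(OC)cc1)[C@H](O[Si](C)(C)C(C)(C)C)/C(C)=C\CC/C(C)=C/C=O
F5 | step 23 | 9β‑{2‑[bis(2,2,2‑trifluoroethoxy)phosphoryl]propanoyloxy}‑8α‑[(4‑methoxybenzyl)oxy]germacra‑1(10)Z,4E,11(13)‑trien‑12,6α‑olide | C=C1C(=O)O[C@@H]2/C=C(\C)CC/C=C(/C)[C@@H](OC(=O)C(C)P(=O)(OCC(F)(F)F)OCC(F)(F)F)[C@H](OCc3ccc(OC)cc3)[C@@H]12
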